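Gentiside K is disconnected within its benzene ring rather than at the ester. Ring carbons C1 (bearing the tetracosyl ester), C2 (OH) and C3 (OH), together with the carboxyl carbon, are the four carbons of a 4-oxygenated acetoacetate; the unsubstituted C4–C5–C6 stretch is a masked malonaldehyde. A Lewis-acid-mediated formal [3+3] cyclocondensation forges the C3–C4 and C1–C6 bonds, closes the six-membered ring and aromatises it in one operation, delivering the 1,2,3-substitution pattern with the C24 ester already in place. Its precursor is the 1,3-bis(trimethylsilyloxy)diene of tetracosyl 4-(benzyloxy)acetoacetate, reached in three steps; one hydrogenolysis then frees the catechol.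

Key step: step 4

Assumption: the target has no stereocentre and no stereogenic double bond, so it is achiral and no stereocontrol is needed. The alkene geometries of 4, 5 and 7 and the transient stereocentres of 7 and 8 are left undefined because all are erased on aromatisation. Ethyl 4-(benzyloxy)-3-oxobutanoate is taken as a catalogue chemical.

Step 1
Reactants: 1 ethyl 4-(benzyloxy)-3-oxobutanoate; 2 1-tetracosanol
Product: 3 tetracosyl 4-(benzyloxy)-3-oxobutanoate
Conditions: 1 (1.3 equiv), 2 (1.0 equiv), DMAP (0.2 equiv), toluene, reflux, EtOH removed by slow distillation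
Reagents that add atoms: none
Why: DMAP-catalysed transesterification of a β-keto ester, a class that exchanges its alkoxy group far more readily than simple esters, is driven to the long-chain ester by removing ethanol, while the ketone and benzyl ether are inert and no stereocentre is formed.

Step 2
Reactants: 3 tetracosyl 4-(benzyloxy)-3-oxobutanoate
Product: 4 tetracosyl 4-(benzyloxy)-3-(trimethylsilyloxy)but-2-enoate (E/Z mixture)
Conditions: TMSCl (1.8 equiv), Et3N (1.6 equiv), toluene, 20 °C; filtration under Ar, concentration, used crude
Reagents that add atoms: chlorotrimethylsilane, C[Si](C)(C)Cl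
Why: Enol O-silylation of a β-keto ester under soft-enolisation conditions takes place at the strongly enolised C2–C3 unit to give the conjugated β-silyloxy enoate, leaving the C4 methylene, the benzyl ether and the ester untouched, with no stereocentre formed.

Step 3
Reactants: 4 tetracosyl 4-(benzyloxy)-3-(trimethylsilyloxy)but-2-enoate
Product: 5 4-(benzyloxy)-1-(tetracosyloxy)-1,3-bis(trimethylsilyloxy)buta-1,3-diene (geometry of no consequence)
Conditions: LDA (commercial solution, 1.5 equiv), THF (dilute), −78 °C; TMSCl (1.5 equiv), −78 → 20 °C; hexane, filtration under Ar, used crude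
Reagents that add atoms: chlorotrimethylsilane, C[Si](C)(C)Cl
Why: Kinetic γ-deprotonation of the β-silyloxy enoate by LDA gives the extended lithium dienolate, which TMSCl traps on the ester oxygen (O-silylation of an ester enolate) to give the Chan-type 1,3-bis(silyloxy)-1,3-diene, with no stereocentre formed.

Step 4
Reactants: 5 4-(benzyloxy)-1-(tetracosyloxy)-1,3-bis(trimethylsilyloxy)buta-1,3-diene; 6 1,1,3,3-tetramethoxypropane
Product: 9 tetracosyl 3-(benzyloxy)-2-hydroxybenzoate, via open-chain acetal adduct 7 (not isolated), via dimethoxycyclohexanone ester 8 (not isolated)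
Conditions: 6 (1.1 equiv), TMSOTf (0.2 equiv), CH2Cl2 (dilute), −78 → 20 °C; then 10% aq HCl
Reagents that add atoms: none
Why: TMSOTf ionises one acetal terminus of 6 to a methoxycarbenium ion that is captured by the terminal diene carbon (C4 of 5, future ring C3) in a vinylogous Mukaiyama-type addition, forming the C3–C4 ring bond, releasing Me3SiOMe and leaving silyl enol ether 7. Ionisation of the second acetal then lets the α-carbon of 7 (future ring C1) attack the new oxocarbenium ion, forming the C1–C6 bond and closing the six-membered carbocycle 8 in a 6-(enolendo)-exo-trig mode as 7 is drawn, or 6-(enolexo)-exo-trig if the silyl group sits on the ester oxygen as a ketene acetal, both being favoured closures. Two β-eliminations of methanol followed by enolisation, completed by the acidic work-up, should convert 8 into the aromatic salicylate 9 with the benzyloxy group at C3 and the C24 ester at C1. The closest known reaction type is the Chan-type Lewis-acid-mediated formal [3+3] cyclocondensation of 1,3-bis(silyloxy)-1,3-dienes with malonaldehyde bis(dimethyl acetal), which gives salicylates unsubstituted at C4–C6. No stereocentre survives, since the transient ones in 7 and 8 are erased on aromatisation. The step needs C- rather than O-alkylation at both diene termini and ring closure rather than a second intermolecular alkylation, which the soft carbon nucleophilicity of the silyl enol ethers and the intramolecular, dilute second step secure, while regiochemistry cannot go wrong because 6 is symmetric and either order of bond formation leads to the same arene.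

Step 5
Reactants: 9 tetracosyl 3-(benzyloxy)-2-hydroxybenzoate
Product: 10 Gentiside K (tetracosyl 2,3-dihydroxybenzoate)
Conditions: H2 (1 atm), 10% Pd/C, EtOAc–THF, 25–40 °C; filtration under Ar
Reagents that add atoms: none
Why: Heterogeneous catalytic hydrogenolysis cleaves only the benzylic C–O bond of the aryl benzyl ether, since the alkyl ester, the arene and the phenols are inert to H2 over Pd/C at ambient pressure, so the catechol is released without any stereochemical issue.

Compound list
1 | ethyl 4-(benzyloxy)-3-oxobutanoate | CCOC(=O)CC(=O)COCc1ccccc1 | starting material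
2 | 1-tetracosanol | CCCCCCCCCCCCCCCCCCCCCCCCO | starting material
3 | tetracosyl 4-(benzyloxy)-3-oxobutanoate | CCCCCCCCCCCCCCCCCCCCCCCCOC(=O)CC(=O)COCc1ccccc1 | intermediate
4 | tetracosyl 4-(benzyloxy)-3-(trimethylsilyloxy)but-2-enoate (E/Z mixture) | CCCCCCCCCCCCCCCCCCCCCCCCOC(=O)C=C(O[Si](C)(C)C)COCc1ccccc1 | intermediate
5 | 4-(benzyloxy)-1-(tetracosyloxy)-1,3-bis(trimethylsilyloxy)buta-1,3-diene (geometry of no consequence) | CCCCCCCCCCCCCCCCCCCCCCCCOC(O[Si](C)(C)C)=CC(O[Si](C)(C)C)=COCc1ccccc1 | intermediate
6 | 1,1,3,3-tetramethoxypropane | COC(CC(OC)OC)OC | starting material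
7 | tetracosyl 4-(benzyloxy)-5,7,7-trimethoxy-3-(trimethylsilyloxy)hept-2-enoate (open-chain acetal adduct, isomer mixture) | CCCCCCCCCCCCCCCCCCCCCCCCOC(=O)C=C(O[Si](C)(C)C)C(OCc1ccccc1)C(OC)CC(OC)OC | intermediate
8 | tetracosyl 3-(benzyloxy)-4,6-dimethoxy-2-oxocyclohexane-1-carboxylate (diastereomer mixture) | CCCCCCCCCCCCCCCCCCCCCCCCOC(=O)C1C(OC)CC(OC)C(OCc2ccccc2)C1=O | intermediate
9 | tetracosyl 3-(benzyloxy)-2-hydroxybenzoate | CCCCCCCCCCCCCCCCCCCCCCCCOC(=O)c1cccc(OCc2ccccc2)c1O | intermediate
10 | Gentiside K, tetracosyl 2,3-dihydroxybenzoate (achiral) | CCCCCCCCCCCCCCCCCCCCCCCCOC(=O)c1cccc(O)c1O | target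

Total step count: 5
Longest linear sequence: 5 steps (1 → 3 → 4 → 5 → 9 → 10)

Steps most likely to fail

Step 4. The diene may be protodesilylated back to the keto ester faster than it is alkylated. The open-chain adduct may also be alkylated by a second acetal molecule instead of closing. The waxy substrate may leave solution at low temperature, so that elimination stalls before aromatisation. The fallback abandons the ring construction and esterifies a preformed arene. It sets out from compound 2: Steglich esterification of purchased 2,3-bis(benzyloxy)benzoic acid with 2 (EDC·HCl, DMAP, CH2Cl2, 20 °C) should give tetracosyl 2,3-bis(benzyloxy)benzoate F1. Hydrogenolysis of both benzyl ethers (H2, Pd/C, EtOAc–THF) comes back to the route at compound 10.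

Step 3. γ-Deprotonation may be incomplete because the C24 ester precipitates from THF at −78 °C. Silylation may occur on carbon instead of oxygen, and the silyl ketene acetal may hydrolyse during handling. The fallback builds the ring on the short-chain ester and attaches the chain afterwards. It sets out from compound 1: TMSCl/Et3N should give ethyl 4-(benzyloxy)-3-(trimethylsilyloxy)but-2-enoate F2. LDA then TMSCl (THF, −78 °C) should give 4-(benzyloxy)-1-ethoxy-1,3-bis(trimethylsilyloxy)buta-1,3-diene F3. The same TMSOTf-mediated cyclocondensation with 6 should give ethyl 3-(benzyloxy)-2-hydroxybenzoate F4. Titanate-catalysed transesterification of this salicylate with 2 (Ti(OiPr)4 cat., xylene, 140 °C, ethanol distilled off) comes back to the route at compound 9.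

Step 1. The ester exchange may stall at equilibrium if ethanol is not removed efficiently, and prolonged heating may cause self-condensation of the β-keto ester. The fallback replaces the equilibrium by an irreversible acyl transfer. It sets out from compound 2: benzyloxyacetyl chloride and Meldrum's acid (pyridine, CH2Cl2, 0 °C) should give 5-[2-(benzyloxy)-1-hydroxyethylidene]-2,2-dimethyl-1,3-dioxane-4,6-dione F5. Heating this with 2 in toluene at 90–110 °C, with loss of acetone and carbon dioxide, comes back to the route at compound 3.

Further compounds
F1 | step 4 | tetracosyl 2,3-bis(benzyloxy)benzoate | CCCCCCCCCCCCCCCCCCCCCCCCOC(=O)c1cccc(OCc2ccccc2)c1OCc1ccccc1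
F2 | step 3 | ethyl 4-(benzyloxy)-3-(trimethylsilyloxy)but-2-enoate (E/Z mixture) | CCOC(=O)C=C(O[Si](C)(C)C)COCc1ccccc1
F3 | step 3 | 4-(benzyloxy)-1-ethoxy-1,3-bis(trimethylsilyloxy)buta-1,3-diene (geometry of no consequence) | CCOC(O[Si](C)(C)C)=CC(O[Si](C)(C)C)=COCc1ccccc1
F4 | step 3 | ethyl 3-(benzyloxy)-2-hydroxybenzoate | CCOC(=O)c1cccc(OCc2ccccc2)c1O
F5 | step 1 | 5-[2-(benzyloxy)-1-hydroxyethylidene]-2,2-dimethyl-1,3-dioxane-4,6-dione | CC1(C)OC(=O)C(=C(O)COCc2ccccc2)C(=O)O1
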